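**Plan**
- Retrosynthetic cuts: first the ester C–O bond between the primary CH2–O and the (Z)-2-(hydroxymethyl)but-2-enoyl group, then the allylic CH2–CH= bond of the cinnamyl arm, last the aryl–carbonyl bond of a ketone precursor of the carbinol.
- Enabling feature: C-2 of the propyl chain (next to the p-anisyl carbinol) carries two one-carbon arms, CH2–O and CH2–CH=; joined through one oxygen they form an oxetane whose C-3 is not a stereocentre, so the target is a ring-opened 3-substituted oxetane.
- Forward, arm A: oxetane-3-carboxylic acid → Weinreb amide → aryl ketone → (S)-carbinol by Noyori hydrogenation (the only external source of chirality).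
- Key event: the (E)-styryl Grignard reagent (from 3,4-dimethoxycinnamic acid) opens the oxetane inside a magnesium chelate of the carbinol; one step forms the C–C bond, sets C-2 and frees the primary hydroxyl.
- Acid: (E)-but-2-enal → (Z)-2-iodobut-2-en-1-ol → TBS ether → I/Li exchange and CO2; the Z geometry is fixed at the iodination and carried through retentive steps, the E-styrene comes from the cinnamic acid.
- Endgame: Mitsunobu esterification of the primary hydroxyl, then desilylation; the target has no carbocyclic or heterocyclic ring besides the arenes, and the oxetane is bought, not built.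

Key step: step 6

Assumption: compounds 1, 4 (THF solution), 7 and 13 are taken as commercial, and the (R)-xylbinap/(R)-daipen ruthenium catalyst is taken to reduce ketone 5 with the facial sense usual for aryl alkyl ketones, which corresponds to (S)-6.

**Route**

Step 1
Reactants: 1 oxetane-3-carboxylic acid
Product: 3 N-methoxy-N-methyloxetane-3-carboxamide, via acyl imidazolide 2 (not isolated)
Conditions: CDI (1.1 equiv), CH2Cl2, 0 °C → rt; then MeNH(OMe)·HCl (1.2 equiv), rt
Reagents that add atoms: N,O-dimethylhydroxylamine hydrochloride, CNOC.Cl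
Why: Amidation through the acyl imidazolide runs under near-neutral conditions that spare the acid-sensitive oxetane.

Step 2
Reactants: 3 N-methoxy-N-methyloxetane-3-carboxamide; 4 (4-methoxyphenyl)magnesium bromide
Product: 5 (4-methoxyphenyl)(oxetan-3-yl)methanone
Conditions: THF, 0 °C; then sat. aq NH4Cl
Reagents that add atoms: none
Why: Weinreb ketone synthesis, in which the chelated tetrahedral adduct resists a second addition and the oxetane is inert to the Grignard reagent in the absence of copper.

Step 3
Reactants: 5 (4-methoxyphenyl)(oxetan-3-yl)methanone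
Product: 6 (S)-(4-methoxyphenyl)(oxetan-3-yl)methanol
Conditions: trans-RuCl2[(R)-xylbinap][(R)-daipen] (0.2 mol %), t-BuOK (2 mol %), H2 (8 atm), i-PrOH, 25 °C
Reagents that add atoms: none
Why: Noyori asymmetric hydrogenation, in which the divalent ruthenium diphosphine–diamine hydride reduces the carbonyl in the outer sphere and tells the flat aryl group from the sec-alkyl oxetanyl group, so the (R)/(R) catalyst should give the (S)-carbinol, while the basic medium leaves the oxetane intact because the ring C–O bonds lie orthogonal to the enolate π system.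

Step 4
Reactants: 7 (E)-3-(3,4-dimethoxyphenyl)prop-2-enoic acid
Product: 8 4-[(E)-2-bromoethenyl]-1,2-dimethoxybenzene
Conditions: NBS (1.05 equiv), Et3N (5 mol %), CH2Cl2, rt
Reagents that add atoms: N-bromosuccinimide, O=C1CCC(=O)N1Br
Why: Catalytic Hunsdiecker-type bromodecarboxylation of an electron-rich cinnamate, whose bromination and decarboxylative elimination should return the (E)-β-bromostyrene.

Step 5
Reactants: 8 4-[(E)-2-bromoethenyl]-1,2-dimethoxybenzene
Product: 10 [(E)-2-(3,4-dimethoxyphenyl)ethenyl]magnesium bromide (Et2O solution used at once), via alkenyllithium 9 (not isolated)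
Conditions: t-BuLi (2.0 equiv), Et2O, −78 °C; then MgBr2·OEt2 (1.0 equiv), −78 → 0 °C
Reagents that add atoms: magnesium bromide diethyl etherate, [Mg+2].[Br-].[Br-].CCOCC
Why: Bromine–lithium exchange with two equivalents of t-BuLi is stereoretentive at the sp2 carbon at low temperature, and transmetalation to magnesium gives a configurationally stable (E)-alkenyl Grignard reagent.

Step 6
Reactants: 6 (S)-(4-methoxyphenyl)(oxetan-3-yl)methanol; 10 [(E)-2-(3,4-dimethoxyphenyl)ethenyl]magnesium bromide
Product: 12 (1S,2S)-2-[(2E)-3-(3,4-dimethoxyphenyl)prop-2-en-1-yl]-1-(4-methoxyphenyl)propane-1,3-diol, via chloromagnesium alkoxide 11 (not isolated)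
Conditions: i-PrMgCl (1.0 equiv), toluene, 0 °C; then CuBr·SMe2 (10 mol %), 10 (2.0 equiv, Et2O), 0 → 35 °C; sat. aq NH4Cl
Reagents that add atoms: none
Why: Proposed new method: deprotonation gives chloromagnesium alkoxide 11, whose magnesium, held by the carbinol oxygen, reaches the oxetane oxygen across the ring, so that a rigid bicyclic chelate (Mg, carbinol O, carbinol C, oxetane C-3, either ring CH2, ring O) activates the ether and fixes the carbinol C–O bond anti to the C-3–H bond; in this chelate the p-anisyl group lies over one ring methylene and the carbinol hydrogen over the other, and the alkenylcuprate formed from 10 and the copper salt attacks, SN2 and anti to the ring oxygen, the methylene on the hydrogen side. The closest known reaction types are the copper-catalysed opening of oxetanes by alkenyl Grignard reagents and chelation-controlled additions next to a metal alkoxide, whereas a diastereotopic-group-selective opening of a 3-substituted oxetane under control of an adjacent carbinol centre has no direct precedent. No ring is closed: the four-membered ring is opened, and this releases the primary hydroxyl that will carry the ester. The new stereocentre (C-2 of 12) is controlled by the (S)-carbinol centre through the chelate, attack at the methylene anti to the aryl group giving the (1S,2S) diol. The step needs group selectivity between the two ring methylenes, secured by the pre-formed magnesium alkoxide in a weakly coordinating solvent, retention of the E geometry, secured by the configurational stability of alkenylcopper species, and freedom from Grob-type fragmentation to 4-methoxybenzaldehyde, which the ring prevents by holding the C–C bond to be cleaved about 115° from the ring C–O bonds instead of antiperiplanar.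

Step 7
Reactants: 13 (E)-but-2-enal
Product: 14 (Z)-2-iodobut-2-enal
Conditions: I2 (1.5 equiv), K2CO3 (1.2 equiv), DMAP (0.2 equiv), THF–H2O (1:1), rt
Reagents that add atoms: iodine, II
Why: Amine-catalysed α-iodination of an enal (conjugate addition of DMAP, iodination of the enolate, E1cB loss of DMAP), which should return the conjugated enal with methyl trans to the formyl group, that is the (Z)-iodide.

Step 8
Reactants: 14 (Z)-2-iodobut-2-enal
Product: 15 (Z)-2-iodobut-2-en-1-ol
Conditions: NaBH4, THF–H2O (9:1), 0 °C
Reagents that add atoms: none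
Why: Borohydride 1,2-reduction of the α-iodo enal leaves the vinyl iodide and the alkene geometry untouched.

Step 9
Reactants: 15 (Z)-2-iodobut-2-en-1-ol
Product: 16 tert-butyl{[(2Z)-2-iodobut-2-en-1-yl]oxy}dimethylsilane
Conditions: TBSCl, imidazole, CH2Cl2, 0 °C → rt
Reagents that add atoms: tert-butyldimethylsilyl chloride, CC(C)(C)[Si](C)(C)Cl
Why: Standard silylation of a primary allylic alcohol, needed so that the hydroxyl neither quenches the organolithium nor competes in the esterification.

Step 10
Reactants: 16 tert-butyl{[(2Z)-2-iodobut-2-en-1-yl]oxy}dimethylsilane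
Product: 18 (2Z)-2-({[tert-butyl(dimethyl)silyl]oxy}methyl)but-2-enoic acid, via alkenyllithium 17 (not isolated)
Conditions: t-BuLi (2.1 equiv), Et2O, −78 °C; then CO2 (g), −78 → 0 °C; cold 0.5 M HCl to pH 3
Reagents that add atoms: carbon dioxide, O=C=O
Why: Iodine–lithium exchange is stereoretentive and fast at −78 °C, where the retro-Brook silyl shift is slow, and carboxylation places the carboxyl group cis to the methyl group, giving the (Z)-acid of the angelate type.

Step 11
Reactants: 12 (1S,2S)-2-[(2E)-3-(3,4-dimethoxyphenyl)prop-2-en-1-yl]-1-(4-methoxyphenyl)propane-1,3-diol; 18 (2Z)-2-({[tert-butyl(dimethyl)silyl]oxy}methyl)but-2-enoic acid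
Product: 19 (2S,3S)-2-[(2E)-3-(3,4-dimethoxyphenyl)prop-2-en-1-yl]-3-hydroxy-3-(4-methoxyphenyl)propyl (2Z)-2-({[tert-butyl(dimethyl)silyl]oxy}methyl)but-2-enoate
Conditions: PPh3 (1.2 equiv), DIAD (1.2 equiv), 18 (1.1 equiv), THF, 0 °C → rt
Reagents that add atoms: none
Why: Mitsunobu esterification activates the unhindered primary hydroxyl in preference to the hindered secondary benzylic one and alkylates the carboxylate without activating the acyl group, so the (Z)-enoate cannot isomerise by conjugate addition–elimination and no stereocentre is touched.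

Step 12
Reactants: 19 (2S,3S)-2-[(2E)-3-(3,4-dimethoxyphenyl)prop-2-en-1-yl]-3-hydroxy-3-(4-methoxyphenyl)propyl (2Z)-2-({[tert-butyl(dimethyl)silyl]oxy}methyl)but-2-enoate
Product: 20 (2S,3S)-2-[(2E)-3-(3,4-dimethoxyphenyl)prop-2-en-1-yl]-3-hydroxy-3-(4-methoxyphenyl)propyl (2Z)-2-(hydroxymethyl)but-2-enoate
Conditions: HF·pyridine, pyridine, THF, 0 °C → rt
Reagents that add atoms: none
Why: Buffered fluoride cleavage of the primary allylic TBS ether avoids base-induced acyl migration to the secondary hydroxyl, ionisation of the p-methoxybenzylic alcohol and isomerisation of the (Z)-enoate.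

**Compound list**
1 | oxetane-3-carboxylic acid | OC(=O)C1COC1 | starting material
2 | (1H-imidazol-1-yl)(oxetan-3-yl)methanone | O=C(C1COC1)n1ccnc1 | intermediate (not isolated)
3 | N-methoxy-N-methyloxetane-3-carboxamide | CON(C)C(=O)C1COC1 | intermediate
4 | (4-methoxyphenyl)magnesium bromide | COc1ccc([Mg]Br)cc1 | starting material
5 | (4-methoxyphenyl)(oxetan-3-yl)methanone | COc1ccc(cc1)C(=O)C1COC1 | intermediate
6 | (S)-(4-methoxyphenyl)(oxetan-3-yl)methanol | O[C@@H](C1COC1)c1ccc(OC)cc1 | intermediate
7 | (E)-3-(3,4-dimethoxyphenyl)prop-2-enoic acid | OC(=O)/C=C/c1ccc(OC)c(OC)c1 | starting material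
8 | 4-[(E)-2-bromoethenyl]-1,2-dimethoxybenzene | Br/C=C/c1ccc(OC)c(OC)c1 | intermediate
9 | [(E)-2-(3,4-dimethoxyphenyl)ethenyl]lithium | [Li]/C=C/c1ccc(OC)c(OC)c1 | intermediate (not isolated)
10 | [(E)-2-(3,4-dimethoxyphenyl)ethenyl]magnesium bromide | Br[Mg]/C=C/c1ccc(OC)c(OC)c1 | intermediate
11 | chloromagnesium (S)-(4-methoxyphenyl)(oxetan-3-yl)methanolate | Cl[Mg]O[C@@H](C1COC1)c1ccc(OC)cc1 | intermediate (not isolated)
12 | (1S,2S)-2-[(2E)-3-(3,4-dimethoxyphenyl)prop-2-en-1-yl]-1-(4-methoxyphenyl)propane-1,3-diol | OC[C@H](C/C=C/c1ccc(OC)c(OC)c1)[C@H](O)c1ccc(OC)cc1 | intermediate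
13 | (E)-but-2-enal | C/C=C/C=O | starting material
14 | (Z)-2-iodobut-2-enal | C/C=C(\I)C=O | intermediate
15 | (Z)-2-iodobut-2-en-1-ol | C/C=C(\I)CO | intermediate
16 | tert-butyl{[(2Z)-2-iodobut-2-en-1-yl]oxy}dimethylsilane | C/C=C(\I)CO[Si](C)(C)C(C)(C)C | intermediate
17 | [(2E)-1-{[tert-butyl(dimethyl)silyl]oxy}but-2-en-2-yl]lithium | C/C=C(\[Li])CO[Si](C)(C)C(C)(C)C | intermediate (not isolated)
18 | (2Z)-2-({[tert-butyl(dimethyl)silyl]oxy}methyl)but-2-enoic acid | C/C=C(/CO[Si](C)(C)C(C)(C)C)C(=O)O | intermediate
19 | (2S,3S)-2-[(2E)-3-(3,4-dimethoxyphenyl)prop-2-en-1-yl]-3-hydroxy-3-(4-methoxyphenyl)propyl (2Z)-2-({[tert-butyl(dimethyl)silyl]oxy}methyl)but-2-enoate | C/C=C(/CO[Si](C)(C)C(C)(C)C)C(=O)OC[C@H](C/C=C/c1ccc(OC)c(OC)c1)[C@H](O)c1ccc(OC)cc1 | intermediate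
20 | (2S,3S)-2-[(2E)-3-(3,4-dimethoxyphenyl)prop-2-en-1-yl]-3-hydroxy-3-(4-methoxyphenyl)propyl (2Z)-2-(hydroxymethyl)but-2-enoate | C/C=C(/CO)C(=O)OC[C@H](C/C=C/c1ccc(OC)c(OC)c1)[C@H](O)c1ccc(OC)cc1 | target

**Count**
Total steps: 12. Longest linear sequence: 6 steps (1, 2, 3, 6, 11, 12; the acid branch 7, 8, 9, 10, 11, 12 is equally long).

**Steps most likely to fail**

1. Step 6 (Proposed new method). What may go wrong: the chelate may be lost, with opening through open conformers or after activation by external magnesium halide, so that the two ring methylenes are attacked without discrimination. The β-branched oxetane may also open slowly, leaving room for halide to open the ring instead. Fallback, setting out from carbinol 6 and bromide 8 and coming back at diol 12: the choice between the methylenes is handed to a catalyst and the same C–C bond is made in a separate coupling. Carbinol 6 would be silylated (TBSCl, imidazole, DMF) to (S)-tert-butyl[(4-methoxyphenyl)(oxetan-3-yl)methoxy]dimethylsilane F1. The oxetane would then be opened with TMSBr under a chiral squaramide hydrogen-bond-donor catalyst (toluene–Et2O, −78 °C), a known enantioselective desymmetrisation of 3-substituted oxetanes, with the catalyst antipode matched to the resident centre, to give tert-butyl{[(1S,2S)-3-bromo-1-(4-methoxyphenyl)-2-{[(trimethylsilyl)oxy]methyl}propoxy]}dimethylsilane F2. Nickel-catalysed reductive cross-electrophile coupling of F2 with bromide 8 (NiBr2(dme), 4,4′-di-tert-butyl-2,2′-bipyridine, Mn powder, DMA) should form the CH2–CH= bond with retention of the E geometry and give tert-butyl{[(1S,2S)-2-[(2E)-3-(3,4-dimethoxyphenyl)prop-2-en-1-yl]-1-(4-methoxyphenyl)-3-[(trimethylsilyl)oxy]propoxy]}dimethylsilane F3. TBAF in THF would then remove both silyl groups and return diol 12.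

2. Step 11. What may go wrong: the p-methoxybenzylic secondary hydroxyl may also be activated and then ionise, eliminate or be esterified with loss of configuration, or the activated primary carbinol may cyclise onto the secondary hydroxyl. Fallback, setting out from diol 12 and acid 18 and coming back at ester 19: the acid is activated instead of the alcohol. Acid 18 would be converted with 2,4,6-trichlorobenzoyl chloride and Et3N in toluene into (2Z)-2-({[tert-butyl(dimethyl)silyl]oxy}methyl)but-2-enoic 2,4,6-trichlorobenzoic anhydride F4. F4 would be heated with diol 12 in toluene without DMAP (Yamaguchi esterification in the variant used for angelates, where leaving out the nucleophilic catalyst suppresses Z to E isomerisation); the primary hydroxyl should be acylated first and give 19.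

3. Step 3. What may go wrong: facial discrimination between the aryl group and the oxetan-3-yl group may be insufficient, or turnover of the electron-rich ketone may be slow. Fallback, setting out from Weinreb amide 3 and coming back at carbinol 6: the stereocentre is made by C–C bond formation instead of reduction. Amide 3 would be reduced with LiAlH4 (0.5 equiv, THF, −78 °C) to oxetane-3-carbaldehyde F5, used at once. The mixed arylzinc from 4-methoxyphenylboronic acid and Et2Zn would then be added under a chiral β-amino alcohol ligand (catalytic asymmetric aryl transfer to an aldehyde), the ligand antipode being the one that gives (S)-6.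

**Further compounds**
F1 | step 6 | (S)-tert-butyl[(4-methoxyphenyl)(oxetan-3-yl)methoxy]dimethylsilane | CC(C)(C)[Si](C)(C)O[C@@H](C1COC1)c1ccc(OC)cc1
F2 | step 6 | tert-butyl{[(1S,2S)-3-bromo-1-(4-methoxyphenyl)-2-{[(trimethylsilyl)oxy]methyl}propoxy]}dimethylsilane | C[Si](C)(C)OC[C@H](CBr)[C@H](O[Si](C)(C)C(C)(C)C)c1ccc(OC)cc1
F3 | step 6 | tert-butyl{[(1S,2S)-2-[(2E)-3-(3,4-dimethoxyphenyl)prop-2-en-1-yl]-1-(4-methoxyphenyl)-3-[(trimethylsilyl)oxy]propoxy]}dimethylsilane | C[Si](C)(C)OC[C@H](C/C=C/c1ccc(OC)c(OC)c1)[C@H](O[Si](C)(C)C(C)(C)C)c1ccc(OC)cc1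
F4 | step 11 | (2Z)-2-({[tert-butyl(dimethyl)silyl]oxy}methyl)but-2-enoic 2,4,6-trichlorobenzoic anhydride | C/C=C(/CO[Si](C)(C)C(C)(C)C)C(=O)OC(=O)c1c(Cl)cc(Cl)cc1Cl
F5 | step 3 | oxetane-3-carbaldehyde | O=CC1COC1
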